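Slowness is what I read here: how little the rate of Prd formation gains when more Sub goes in, and what that leaves for a much larger charge.

| flask | Sub | Rgt | Cat | time |
|---|---|---|---|---|
| spring | 120 mM | 300 mM | 6.00 mM |  |
| midnight | 120 mM | 450 mM | 6.00 mM |  |
| autumn | 360 mM | 300 mM | 6.00 mM |  |
| winter | 870 mM | 300 mM | 6.00 mM | 6.0 min |

| run | time / min | [Prd] / mM |
|---|---|---|
| spring run | 0.22 | 0.3 |
| spring run | 0.65 | 3.8 |
| spring run | 1.2 | 8.9 |
| spring run | 2.0 | 18.0 |
| spring run | 2.8 | 27.4 |
| spring run | 3.8 | 37.9 |
| spring run | 4.8 | 49.3 |
| spring run | 6.0 | 61.5 |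
| midnight run | 0.22 | 1.1 |
| midnight run | 0.65 | 4.4 |
| midnight run | 1.2 | 12.4 |
| midnight run | 2.0 | 23.4 |
| midnight run | 2.8 | 33.8 |
| midnight run | 3.8 | 46.3 |
| midnight run | 4.8 | 58.6 |
| midnight run | 6.0 | 71.9 |
| autumn run | 0.22 | 0.6 |
| autumn run | 0.65 | 4.5 |
| autumn run | 1.2 | 10.4 |
| autumn run | 2.0 | 20.6 |
| autumn run | 2.8 | 31.4 |
| autumn run | 3.8 | 44.0 |
| autumn run | 4.8 | 56.0 |
| autumn run | 6.0 | 70.3 |

(scatter of a reading: 0.4 mM)

1. the exponent of [Sub] in the starting rate at the charge of the spring run (at the point where two percent of the Sub have become Prd) (one fixed amount of Prd, the same in the runs compared)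
2. the exponent of [Rgt] in the starting rate at the charge of the spring run (at the point where two percent of the Sub have become Prd)
3. Prd in the winter run at 6.0 min, as a share of the Sub charged

- Overall: Sub + Rgt -> Prd, with Cat as catalyst.
- Constant volume, constant temperature.
- Bound and free are read together.
- An order is taken over about fifteen percent of the charge, up and down.

I read the tables from their later rows, past the short lag. From 2.8 min to 6.0 min the spring column climbs at 10.7 mM min⁻¹ and the autumn column at 12.2 mM min⁻¹. Autumn holds 3.00 times the Sub, yet its slope is up by a factor of 1.14. Over that stretch spring keeps on average 63.0% of its charge and autumn 85.9%.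

At one Rgt and Cat charge I take the slope as a ceiling times Sub/(K + Sub). The two slopes then give the reading 14.7 mM, which is 12.3% of the spring charge. K is the Sub level at which the slope stands at half its ceiling, the half-saturation constant. It carries the scatter of the slopes.

In that form the exponent of Sub is K/(K + Sub), which is 0.111 at the spring charge. Apart from K, the midnight column, read against spring at 2.8 min, gives a reading of 0.518 for the exponent of Rgt.

For the winter run I assume it makes about what autumn makes, so it keeps 94.2% of its charge. That puts it at 98.2% of the ceiling, against 95.4% for autumn. Scaling the autumn reading at 6.0 min by that ratio gives 8.32% of the winter charge. This is less than the 34.5% of the Sub that its Rgt charge covers, so Rgt, the limiting reagent there, sets no end within 6.0 min.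

The forecast gives 0.14 (0.04 to 0.27) for Sub, 0.5 (0.3 to 0.7) for Rgt, and 8.4% (7% to 9.2%) for the winter share. Its range reaches lower on the ground that “Substrate inhibition cannot be excluded”. My share is a little lower than its value.

The winter run gives 8.32% at 6.0 min, with exponents 0.12 for Sub and 0.48 for Rgt.

    E + Sub → L + Byp (120.6 M⁻¹ min⁻¹)
    L + Rgt → Prd + E (63.60 M⁻¹ min⁻¹)
    Cat + Rgt → E + Rgt (71.40 M⁻¹ min⁻¹)
    2 Rgt ⇌ Rgt2, settled at all times (95.40 M⁻¹)

The slowness of Cat + Rgt → E + Rgt moves the readings by 9.8 in units of the scatter, root mean square. I now put K on the autumn run beyond its last reading, where 19.5% of the charge has turned. On the way to a quarter of the charge it keeps about 77.7% of its Sub, so K gives a slope of 12.1 mM min⁻¹ and an arrival at 7.63 min. In the autumn run, the Prd made comes to a quarter of the charge at 7.77 min.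

The data are calculated on assumed constants, noise included.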